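**Retrosynthetic overview**

- The target is reached from its bis(methoxymethyl) ether; the last step only frees the C7 and C4' phenols.
- Ring C is disconnected at O1–C8a and at C2–C3: a one-pot formal hetero-(4+2) annulation of 4-(methoxymethoxy)benzaldehyde with the trimethylsilyl enol ether of a ring A methyl ketone that carries fluorine on C8a.
- Enabling feature: C8a of ring A is ortho to the C4 carbonyl of ring C, so C4(=O)–C4a=C8a–O1 is a vinylogous ester and O1–C8a is its β-C–O bond. With fluorine on C8a, the unit C3=C4(OSiMe3)–C4a=C8a–F is a ring-A-fused 1-halo-3-silyloxydiene; its aldol adduct closes ring C by displacing fluoride at C8a.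
- The ring A pattern (prenyl at C6 and C8, oxygen at C7) is set beforehand on 2'-fluoro-4'-hydroxyacetophenone by twofold ortho-iodination and twofold Stille prenylation.
- Ring order: rings A and B are bought as benzenes; ring C is the only ring made, and it is made last.

Key step: step 5

Assumption: the (R)-tryptophan-derived oxazaborolidinone is taken to direct the enol silane to the Si face of the aryl aldehyde (mirror image of the Re-face preference of the (S)-catalyst, recalled and not verified; if the sense is opposite, the (S)-catalyst is used); the fluoro ketone, the prenylstannane and the aldehyde are taken as purchasable.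

**Step 1**
Reactants: 1 1-(2-fluoro-4-hydroxyphenyl)ethan-1-one
Product: 2 1-(2-fluoro-4-hydroxy-3,5-diiodophenyl)ethan-1-one
Conditions: NIS (2.1 equiv), p-MeC6H4SO3H·H2O (10 mol %), MeCN, 0 °C → rt
Reagents that add atoms: N-iodosuccinimide, O=C1CCC(=O)N1I
Why: Electrophilic aromatic iodination should go to the two positions ortho to the phenol (para is blocked by the acetyl group), which are the only activated ring sites and react faster than the ketone α-position.

**Step 2**
Reactants: 2 1-(2-fluoro-4-hydroxy-3,5-diiodophenyl)ethan-1-one
Product: 3 1-[2-fluoro-3,5-diiodo-4-(methoxymethoxy)phenyl]ethan-1-one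
Conditions: MOMCl (1.5 equiv), i-Pr2NEt (2.0 equiv), CH2Cl2, 0 °C → rt
Reagents that add atoms: chloromethyl methyl ether, COCCl
Why: Williamson-type O-alkylation of the acidic 2,6-diiodophenol gives the MOM acetal, which should survive the Stille coupling, the enolisation, the boron Lewis acid and fluoride.

**Step 3**
Reactants: 3 1-[2-fluoro-3,5-diiodo-4-(methoxymethoxy)phenyl]ethan-1-one; 4 tributyl(3-methylbut-2-en-1-yl)stannane (2.5 equiv)
Product: 5 1-[2-fluoro-4-(methoxymethoxy)-3,5-bis(3-methylbut-2-en-1-yl)phenyl]ethan-1-one
Conditions: Pd(PPh3)4 (10 mol %), DMF, 95 °C, degassed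
Reagents that add atoms: none
Why: Twofold Stille coupling: zerovalent palladium inserts into both C–I bonds (the C–F bond is inert) and the allylic stannane should deliver the prenyl group through its less hindered terminus, giving the linear 3-methylbut-2-enyl arene.

**Step 4**
Reactants: 5 1-[2-fluoro-4-(methoxymethoxy)-3,5-bis(3-methylbut-2-en-1-yl)phenyl]ethan-1-one
Product: 6 ({1-[2-fluoro-4-(methoxymethoxy)-3,5-bis(3-methylbut-2-en-1-yl)phenyl]ethenyl}oxy)trimethylsilane
Conditions: LiN(i-Pr)2 (1.1 equiv), THF, −78 °C; Me3SiCl (1.3 equiv), −78 → 0 °C; pentane, filtration, used crude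
Reagents that add atoms: chlorotrimethylsilane, C[Si](C)(C)Cl
Why: Kinetic enolisation of the methyl ketone (its only enolisable position) followed by O-silylation gives the silyl enol ether, while the acetal, the aryl fluoride and the prenyl groups are inert to the amide base at −78 °C.

**Step 5**
Reactants: 6 ({1-[2-fluoro-4-(methoxymethoxy)-3,5-bis(3-methylbut-2-en-1-yl)phenyl]ethenyl}oxy)trimethylsilane (1.0 equiv); 7 4-(methoxymethoxy)benzaldehyde (1.05 equiv)
Product: 10 (2S)-7-(methoxymethoxy)-2-[4-(methoxymethoxy)phenyl]-6,8-bis(3-methylbut-2-en-1-yl)-2,3-dihydro-4H-1-benzopyran-4-one, via silyl ether aldol 8 (not isolated), via ammonium alkoxide 9 (not isolated)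
Conditions: (R)-2-butyl-4-(1H-indol-3-ylmethyl)-3-(4-methylphenylsulfonyl)-1,3,2-oxazaborolidin-5-one (C22H25BN2O4S, 20 mol %), EtCN, −78 °C; then Bu4N[Ph3SiF2] (30 mol %), THF, −78 → −20 °C; AcOH quench
Reagents that add atoms: none
Why: Proposed new method: the chiral boron Lewis acid binds aldehyde 7 and enol silane 6 adds to its Si face (Mukaiyama aldol with silyl transfer) to give 8; fluoride then strips the silyl group, the freed C2 alkoxide of 9 attacks C8a and expels fluoride, which desilylates the next molecule of 8, so that only Me3SiF is lost overall (closest known reaction types: the oxazaborolidinone-catalysed Mukaiyama aldol–dihydropyranone annulation of aldehydes with 1-methoxy-3-(trimethylsilyloxy)buta-1,3-diene, and fluoride-catalysed SNAr etherification of silyl ethers with activated aryl fluorides). Ring C should close in a 6-endo-trig addition–elimination at C8a, the negative charge being taken up by the C4 carbonyl that lies inside the forming ring. The only stereocenter, C2, is set in the aldol event by the catalyst (Si-face attack gives S) and is not touched afterwards, because the C2–O bond is never broken. The step needs O-arylation to outrun retro-aldol cleavage and β-elimination of 9 as well as base-induced ring opening of 10; the ortho-acyl activation of the C–F bond, the six-membered transition state, the low temperature, the sub-stoichiometric fluoride and the acidic quench are relied on for this. Regioselectivity is not an issue, since ring A carries a single fluorine.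

**Step 6**
Reactants: 10 (2S)-7-(methoxymethoxy)-2-[4-(methoxymethoxy)phenyl]-6,8-bis(3-methylbut-2-en-1-yl)-2,3-dihydro-4H-1-benzopyran-4-one
Product: 11 (2S)-7-hydroxy-2-(4-hydroxyphenyl)-6,8-bis(3-methylbut-2-en-1-yl)-2,3-dihydro-4H-1-benzopyran-4-one
Conditions: HCl (3 M aq., 3 equiv), MeOH, 40 °C
Reagents that add atoms: none
Why: Acid-catalysed transacetalisation to dimethoxymethane should free both phenols under conditions too mild to ionise the C2–O1 bond or to add the C7 phenol to a prenyl double bond, so the (2S) configuration is kept.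

**Compound list**

1 | 1-(2-fluoro-4-hydroxyphenyl)ethan-1-one | CC(=O)c1ccc(O)cc1F | starting material
2 | 1-(2-fluoro-4-hydroxy-3,5-diiodophenyl)ethan-1-one | CC(=O)c1cc(I)c(O)c(I)c1F | intermediate
3 | 1-[2-fluoro-3,5-diiodo-4-(methoxymethoxy)phenyl]ethan-1-one | CC(=O)c1cc(I)c(OCOC)c(I)c1F | intermediate
4 | tributyl(3-methylbut-2-en-1-yl)stannane | CC(C)=CC[Sn](CCCC)(CCCC)CCCC | starting material
5 | 1-[2-fluoro-4-(methoxymethoxy)-3,5-bis(3-methylbut-2-en-1-yl)phenyl]ethan-1-one | CC(=O)c1cc(CC=C(C)C)c(OCOC)c(CC=C(C)C)c1F | intermediate
6 | ({1-[2-fluoro-4-(methoxymethoxy)-3,5-bis(3-methylbut-2-en-1-yl)phenyl]ethenyl}oxy)trimethylsilane | C=C(O[Si](C)(C)C)c1cc(CC=C(C)C)c(OCOC)c(CC=C(C)C)c1F | intermediate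
7 | 4-(methoxymethoxy)benzaldehyde | COCOc1ccc(C=O)cc1 | starting material
8 | (3S)-1-[2-fluoro-4-(methoxymethoxy)-3,5-bis(3-methylbut-2-en-1-yl)phenyl]-3-[4-(methoxymethoxy)phenyl]-3-[(trimethylsilyl)oxy]propan-1-one | O=C(C[C@H](O[Si](C)(C)C)c1ccc(OCOC)cc1)c1cc(CC=C(C)C)c(OCOC)c(CC=C(C)C)c1F | intermediate (not isolated)
9 | tetrabutylammonium (1S)-3-[2-fluoro-4-(methoxymethoxy)-3,5-bis(3-methylbut-2-en-1-yl)phenyl]-1-[4-(methoxymethoxy)phenyl]-3-oxopropan-1-olate | O=C(C[C@H]([O-])c1ccc(OCOC)cc1)c1cc(CC=C(C)C)c(OCOC)c(CC=C(C)C)c1F.CCCC[N+](CCCC)(CCCC)CCCC | intermediate (not isolated)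
10 | (2S)-7-(methoxymethoxy)-2-[4-(methoxymethoxy)phenyl]-6,8-bis(3-methylbut-2-en-1-yl)-2,3-dihydro-4H-1-benzopyran-4-one | CC(C)=CCc1cc2c(c(CC=C(C)C)c1OCOC)O[C@H](c1ccc(OCOC)cc1)CC2=O | intermediate
11 | (2S)-7-hydroxy-2-(4-hydroxyphenyl)-6,8-bis(3-methylbut-2-en-1-yl)-2,3-dihydro-4H-1-benzopyran-4-one | CC(C)=CCc1cc2c(c(CC=C(C)C)c1O)O[C@H](c1ccc(O)cc1)CC2=O | target

**Step count and risks**

Total step count: 6. Longest linear sequence: 6 steps (1 to 11).

Step 5 is the most likely to fail. The freed alkoxide may fragment by retro-aldol cleavage or lose water by β-elimination faster than it displaces fluoride, and residual fluoride may open ring C of the product; each process lowers yield and enantiomeric purity. Facial selectivity in the aldol event may also be incomplete, in which case the enantiomeric purity of 10 would have to be raised by crystallisation. The fallback uses known chemistry, sets out from ketone 5 and rejoins the route at 10. Claisen condensation of 5 with ethyl formate (NaH, THF) should give the enolate of the β-keto aldehyde, sodium (1Z)-3-[2-fluoro-4-(methoxymethoxy)-3,5-bis(3-methylbut-2-en-1-yl)phenyl]-3-oxoprop-1-en-1-olate F1. On warming in DMF this should close by O-arylation of the 1,3-dicarbonyl enolate at the ortho C–F bond (the established route from 2-fluoroaryl 1,3-dicarbonyl compounds to chromones) to 7-(methoxymethoxy)-6,8-bis(3-methylbut-2-en-1-yl)-4H-1-benzopyran-4-one F2. Asymmetric conjugate addition of purchased [4-(methoxymethoxy)phenyl]boronic acid to F2 then sets C2 and gives 10; conditions: Pd(OCOCF3)2, 4-tert-butyl-2-(pyridin-2-yl)-4,5-dihydro-1,3-oxazole in the enantiomer that gives the (2S) product, NH4PF6, H2O, ClCH2CH2Cl, 60 °C.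

Step 3 is the second risk. The allyl unit may transpose on palladium so that coupling occurs through the dimethyl-substituted carbon, and the second coupling at the iodide flanked by fluorine and the acetal may stall. The fallback sets out from 3 and rejoins at 5. Twofold Stille coupling of 3 with allyltributylstannane (Pd(PPh3)4, DMF, 95 °C), where no regiochemical question arises, should give 1-[2-fluoro-4-(methoxymethoxy)-3,5-di(prop-2-en-1-yl)phenyl]ethan-1-one F3. Twofold cross-metathesis of F3 with 2-methylbut-2-ene, using the second-generation Grubbs catalyst (H2IMes)(PCy3)Cl2Ru=CHPh in CH2Cl2 at 40 °C, then converts both allyl groups into prenyl groups and gives 5.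

Step 6 is the third risk. Under protic acid the liberated C7 phenol may add to a neighbouring prenyl double bond, and the benzylic C2–O1 bond may ionise, which would erode the configuration. The fallback sets out from 10 and ends at 11 without a new intermediate. The acetals are cleaved under aprotic conditions by a Lewis acid with a soft thiol trap (ZnBr2, n-PrSH, CH2Cl2, 0 °C), which transfers the methoxymethyl groups to sulfur instead of generating a protic acidic medium.

**Further compounds**

F1 | step 5 | sodium (1Z)-3-[2-fluoro-4-(methoxymethoxy)-3,5-bis(3-methylbut-2-en-1-yl)phenyl]-3-oxoprop-1-en-1-olate | [Na+].[O-]/C=C\C(=O)c1cc(CC=C(C)C)c(OCOC)c(CC=C(C)C)c1F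
F2 | step 5 | 7-(methoxymethoxy)-6,8-bis(3-methylbut-2-en-1-yl)-4H-1-benzopyran-4-one | O=c1ccoc2c(CC=C(C)C)c(OCOC)c(CC=C(C)C)cc12
F3 | step 3 | 1-[2-fluoro-4-(methoxymethoxy)-3,5-di(prop-2-en-1-yl)phenyl]ethan-1-one | CC(=O)c1cc(CC=C)c(OCOC)c(CC=C)c1F
F0 | step 6 | none | none
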